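**Retrosynthetic overview**

1. Locants C1–C20 follow the target's 6,7-seco-kaurane skeleton (γ-lactone C4–C5–C6(=O)–O–C19; δ-lactone C10–C20–O–C7(=O)–C8–C9; C15 ketone; C17 CH2OH). Target 26 ⇐ 16-methylene-15-ketone 24 (C17 from formaldehyde, C17–OH by conjugate borylation/oxidation) ⇐ pentacycle 23.
2. Ring A (C1–C5, C10) is closed last, through C5–C10, by 6-exo cyclisation of the C5 radical of α-chloro γ-lactone 22 onto its enol δ-lactone C10=C20. Enabling feature: C10 carries the lactone carbon C20, so at the enol-lactone level it is the nucleophilic β-carbon of an enol ester, and C5 is α to the γ-lactone carbonyl C6 (electrophilic radical); the C4–C3–C2–C1 chain holds the two 1,6.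
3. 22 ⇐ ester 19 by a tether-directed Conia-ene closure (C9–C10 bond and δ-lactone ring), C11 reduction and a 1,3-hydrogen shift; 19 ⇐ bridgehead acid 6 + alkynol 17 (C7–O–C20 ester).
4. 6 ⇐ tert-butyl 2-oxocyclopentane-1-carboxylate (ring D): asymmetric allylation (C8), dehydrogenation, Wacker oxidation, intramolecular Michael addition (C12–C13, ring C). 17 ⇐ menthyloxybutenolide 8 (γ-lactone ring; quaternary C4 by conjugate addition) + bromide 11.
5. Order of ring formation: ring D (bought) → ring C (step 4); γ-lactone (bought, re-closed in step 10) → δ-lactone (step 12) → ring A (step 15).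

Key step: step 15

Remark: acetal 8 is assumed to crystallise as the (5R)-diastereomer under epimerising conditions, as its 4-unsubstituted parent does; the chlorine-bearing carbon (C5) of 14–22 is carried as both epimers, because it becomes a radical centre in step 15, and is left undefined in their SMILES. Small intermediates are named with their own ring numbering.

**Route**

Step 1
Reactants: 1 tert-butyl 2-oxocyclopentane-1-carboxylate
Product: 2 tert-butyl (1S)-2-oxo-1-(prop-2-en-1-yl)cyclopentane-1-carboxylate
Conditions: allyl bromide, N-(9-anthracenylmethyl)cinchonidinium or -cinchoninium bromide (10 mol %, the pseudo-enantiomer that delivers the (S)-ester), CsOH·H2O, toluene, −40 °C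
Reagents that add atoms: allyl bromide, C=CCBr
Why: Asymmetric phase-transfer C-alkylation of a cyclic β-keto ester, in which the chiral ammonium enolate ion pair is allylated on one face and so sets the quaternary centre C8.

Step 2
Reactants: 2 tert-butyl (1S)-2-oxo-1-(prop-2-en-1-yl)cyclopentane-1-carboxylate
Product: 3 tert-butyl (1R)-2-oxo-1-(prop-2-en-1-yl)cyclopent-3-ene-1-carboxylate
Conditions: IBX (2-iodoxybenzoic acid, 2 equiv), DMSO, 70 °C
Reagents that add atoms: none
Why: IBX-mediated α,β-dehydrogenation of a ketone, which can only run toward C16 because C8 is quaternary, so the C13=C16 enone forms regiospecifically and C8 is untouched (the descriptor changes only through the priority rules).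

Step 3
Reactants: 3 tert-butyl (1R)-2-oxo-1-(prop-2-en-1-yl)cyclopent-3-ene-1-carboxylate
Product: 4 tert-butyl (1S)-2-oxo-1-(2-oxopropyl)cyclopent-3-ene-1-carboxylate
Conditions: PdCl2 (10 mol %), CuCl (1 equiv), O2 (1 atm), DMF/H2O (7:1), rt
Reagents that add atoms: water, O
Why: Wacker–Tsuji oxidation of the terminal alkene gives the methyl ketone (Markovnikov), turning the allyl group into the acetonyl arm C9–C11(=O)–C12 without touching the electron-poor enone.

Step 4
Reactants: 4 tert-butyl (1S)-2-oxo-1-(2-oxopropyl)cyclopent-3-ene-1-carboxylate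
Product: 5 tert-butyl (1S,5S)-3,7-dioxobicyclo[3.2.1]octane-1-carboxylate
Conditions: 1,8-diazabicyclo[5.4.0]undec-7-ene (0.2 equiv), MeCN, 40 °C
Reagents that add atoms: none
Why: Intramolecular Michael addition (6-exo-trig) of the methyl-ketone enolate carbon C12 to the enone carbon C13 closes ring C, and because the three-atom arm can reach C13 only on the face on which it is attached at C8, C13 is fixed by C8.

Step 5
Reactants: 5 tert-butyl (1S,5S)-3,7-dioxobicyclo[3.2.1]octane-1-carboxylate
Product: 6 (1S,5S)-3,7-dioxobicyclo[3.2.1]octane-1-carboxylic acid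
Conditions: CF3CO2H/CH2Cl2 (1:4), 0 °C → rt
Reagents that add atoms: none
Why: Acidolysis of the tert-butyl ester frees the bridgehead acid, which as a bridgehead β-keto acid cannot decarboxylate through an enol.

Step 6
Reactants: 7 5-hydroxy-4-methylfuran-2(5H)-one
Product: 8 (5R)-4-methyl-5-{[(1R,2S,5R)-5-methyl-2-(propan-2-yl)cyclohexyl]oxy}furan-2(5H)-one
Conditions: (1R,2S,5R)-menthol, 10-camphorsulfonic acid (cat.), toluene, reflux with removal of water; crystallisation from hexane with re-equilibration of the mother liquor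
Reagents that add atoms: (1R,2S,5R)-menthol, CC(C)[C@@H]1CC[C@@H](C)C[C@H]1O
Why: Acid-catalysed acetal exchange of the pseudo-acid with menthol, in which the epimerisable acetal carbon C19 is funnelled into the crystalline (5R)-diastereomer (crystallisation-induced diastereomer transformation).

Step 7
Reactants: 9 tert-butyldimethyl(prop-2-yn-1-yloxy)silane
Product: 10 5-{[tert-butyl(dimethyl)silyl]oxy}pent-3-yn-1-ol
Conditions: n-BuLi, THF, −78 °C; BF3·OEt2; oxirane, −78 °C; then H2O
Reagents that add atoms: oxirane, C1CO1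
Why: BF3-promoted opening of oxirane by the lithium acetylide (alkynylation of an epoxide) adds the two-carbon unit C2–C3 to the C1≡C10–C20 piece.

Step 8
Reactants: 10 5-{[tert-butyl(dimethyl)silyl]oxy}pent-3-yn-1-ol
Product: 11 [(5-bromopent-2-yn-1-yl)oxy](tert-butyl)dimethylsilane
Conditions: CBr4, PPh3, CH2Cl2, 0 °C
Reagents that add atoms: tetrabromomethane, BrC(Br)(Br)Br
Why: Appel bromination of the primary alcohol under neutral conditions that leave the silyl ether and the alkyne intact.

Step 9
Reactants: 11 [(5-bromopent-2-yn-1-yl)oxy](tert-butyl)dimethylsilane; 8 (5R)-4-methyl-5-(menthyloxy)furan-2(5H)-one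
Product: 14 (4S,5R)-3-chloro-4-{5-[(tert-butyldimethylsilyl)oxy]pent-3-yn-1-yl}-4-methyl-5-{[(1R,2S,5R)-5-methyl-2-(propan-2-yl)cyclohexyl]oxy}oxolan-2-one (both C3 epimers), via Grignard reagent 12 (not isolated), via silyl ketene acetal 13 (not isolated)
Conditions: Mg, THF, rt; then CuBr·SMe2 (10 mol %), Me3SiCl, 8, THF, −78 → −30 °C; then N-chlorosuccinimide, −78 → 0 °C
Reagents that add atoms: N-chlorosuccinimide, O=C1CCC(=O)N1Cl
Why: Copper-catalysed, Me3SiCl-accelerated conjugate addition of the Grignard reagent to the γ-alkoxybutenolide takes place anti to the menthyloxy group and so sets the quaternary centre C4, and the silyl ketene acetal formed is chlorinated in the same flask at the lactone α-carbon.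

Step 10
Reactants: 14 (4S,5R)-3-chloro-4-{5-[(tert-butyldimethylsilyl)oxy]pent-3-yn-1-yl}-4-methyl-5-(menthyloxy)oxolan-2-one
Product: 17 (4S)-3-chloro-4-(5-hydroxypent-3-yn-1-yl)-4-methyloxolan-2-one, via lactol 15 (not isolated), via hydroxy acid 16 (not isolated)
Conditions: CF3CO2H/H2O (4:1), 45 °C; evaporate; NaBH4, EtOH/H2O, 0 °C; then 2 M HCl, rt
Reagents that add atoms: none
Why: Aqueous acid hydrolyses the menthyl acetal and the silyl ether, borohydride reduces the ring-opened aldehyde form of the pseudo-acid, and acidification re-closes the γ-lactone with C19 now a CH2 group, none of which touches C4.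

Step 11
Reactants: 6 (1S,5S)-3,7-dioxobicyclo[3.2.1]octane-1-carboxylic acid; 17 (4S)-3-chloro-4-(5-hydroxypent-3-yn-1-yl)-4-methyloxolan-2-one
Product: 19 5-[(3S)-4-chloro-3-methyl-5-oxooxolan-3-yl]pent-2-yn-1-yl (1S,5S)-3,7-dioxobicyclo[3.2.1]octane-1-carboxylate, via acid chloride 18 (not isolated)
Conditions: (COCl)2, N,N-dimethylformamide (cat.), CH2Cl2, 0 °C → rt; evaporate; then 17, pyridine, 4-(dimethylamino)pyridine (cat.), CH2Cl2, 0 °C → rt
Reagents that add atoms: none
Why: Acylation of the primary propargylic alcohol by the bridgehead acid chloride under nucleophilic catalysis forms the C7–O–C20 ester that becomes the δ-lactone.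

Step 12
Reactants: 19 5-[(3S)-4-chloro-3-methyl-5-oxooxolan-3-yl]pent-2-yn-1-yl (1S,5S)-3,7-dioxobicyclo[3.2.1]octane-1-carboxylate
Product: 20 tricyclic (E)-alkylidene keto lactone (4S,8S,9S,13S): δ-lactone C7(=O)–O–C20H2–C10 fused at C8–C9 to the 11,15-dioxobicyclo[3.2.1]octane, exocyclic C10=C1 with C2 cis to C9, C2–C3 chain to C4 of the α-chloro γ-lactone
Conditions: pyrrolidine (20 mol %), Cu(OTf)2 (10 mol %), PPh3 (20 mol %), 1,4-dioxane, 60 °C
Reagents that add atoms: none
Why: Conia-ene-type 6-exo-dig carbocyclisation under cooperative enamine/copper catalysis, in which only the enamine toward C9 can reach the tethered alkyne and C10 is delivered to the open exo (axial) face of C9, anti to the C15–C16 bridge, to give the cis-fused δ-lactone with the (E)-alkylidene from anti addition.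

Step 13
Reactants: 20 tricyclic (E)-alkylidene keto lactone (4S,8S,9S,13S)
Product: 21 11-alcohol of 20 (4S,8S,9S,11R,13S; equatorial OH, cis to C10)
Conditions: NaBH4, MeOH/CH2Cl2 (1:1), −78 °C
Reagents that add atoms: none
Why: Chemoselective borohydride reduction of the unhindered C11 ketone (C15 is flanked by quaternary C8), with hydride delivered to the face opposite the C1–C2 vinyl arm that overhangs C11, which should give the equatorial (11R) alcohol.

Step 14
Reactants: 21 11-alcohol of 20 (4S,8S,9S,11R,13S)
Product: 22 enol δ-lactone (4S,8S,9S,11R,13S): C10=C20 endocyclic, C1 now CH2, C5–C10 bond still missing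
Conditions: [Ir(cod)(PMePh2)2]PF6 (5 mol %, pre-activated with H2, then degassed), THF, rt
Reagents that add atoms: none
Why: Iridium-hydride catalysed 1,3-hydrogen shift (allyl ester to enol ester isomerisation) through the activated allylic C20–H moves the alkene into conjugation with the lactone oxygen, giving the endocyclic enol δ-lactone.

Step 15
Reactants: 22 enol δ-lactone (4S,8S,9S,11R,13S)
Product: 23 pentacyclic dilactone (4R,5R,8S,9S,10R,11R,13S): 11-hydroxy-15-oxo-6,19:7,20-dilactone with ring A closed, C16 a CH2 group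
Conditions: Bu3SnH (1.3 equiv) and 2,2′-azobis(2-methylpropionitrile) (0.2 equiv) added over 6 h, benzene (0.005 M), 80 °C
Reagents that add atoms: none
Why: Chlorine abstraction by the stannyl radical gives the planar, electrophilic α-lactonyl radical at C5, which adds to C10, the nucleophilic β-carbon of the enol ester, and the resulting α-acyloxy radical at C20 is reduced by Bu3SnH. The closest known reaction type is the reductive cyclisation of α-halo ester radicals onto enol ethers, the polarity-matched pairing of Ueno–Stork and glycal radical chemistry. Ring A is closed in the 6-exo-trig mode through a chair-like transition state in which C9 on C10 lies anti to quaternary C4. C5 is controlled by the tether, since C10 can only bond to the lactone face that carries C3, which gives the cis-fused γ-lactone (H5 cis to the C4 methyl), and C10 is controlled by the tricyclic enol lactone, whose half-chair exposes the face syn to H9 while the other face is screened by pseudo-axial C14 and by C11, so that C5 ends cis to H9 and C1 cis to C11. The step needs exo over endo regioselectivity, which the enol-ester polarity and the ring size secure, and cyclisation faster than hydrogen transfer, which slow addition of the stannane at high dilution secures.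

Step 16
Reactants: 23 pentacyclic dilactone (4R,5R,8S,9S,10R,11R,13S)
Product: 24 16-methylene-15-ketone (4R,5R,8S,9S,10R,11R,13S)
Conditions: paraformaldehyde, N-methylanilinium trifluoroacetate, THF, reflux
Reagents that add atoms: paraformaldehyde (reacts as formaldehyde), C=O
Why: α-Methylenation of the ketone by Mannich-type condensation with formaldehyde and elimination, possible only at C16 because C8 is quaternary, installs C17 as the exocyclic enone.

Step 17
Reactants: 24 16-methylene-15-ketone (4R,5R,8S,9S,10R,11R,13S)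
Product: 25 17-(4,4,5,5-tetramethyl-1,3,2-dioxaborolan-2-yl) ketone (4R,5R,8S,9S,10R,11R,13S,16R)
Conditions: bis(pinacolato)diboron, CuCl (5 mol %), NaOt-Bu (10 mol %), bis[2-(diphenylphosphino)phenyl] ether (5 mol %), MeOH (2 equiv), THF, 0 °C → rt
Reagents that add atoms: bis(pinacolato)diboron, CC1(C)OB(OC1(C)C)B1OC(C)(C)C(C)(C)O1
Why: Copper-catalysed conjugate borylation of the enone places boron on C17, and the enolate is protonated at C16 by methanol from the exo face (syn to C14, away from the C9–C11–C12 bridge), which puts H16 exo and C17 endo as in the target.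

Step 18
Reactants: 25 17-boryl ketone (4R,5R,8S,9S,10R,11R,13S,16R)
Product: 26 target CNP0555433.1 (4R,5R,8S,9S,10R,11R,13S,16S)
Conditions: NaBO3·4H2O, THF/H2O (1:1), 0 °C → rt
Reagents that add atoms: sodium perborate, [Na+].[O-]OB=O
Why: Oxidation of the alkylboronate with perborate proceeds with retention at carbon under mildly basic conditions that should neither epimerise C16 nor cause retro-aldol cleavage, giving the primary alcohol of the target.

**Compound list**

1 | tert-butyl 2-oxocyclopentane-1-carboxylate | CC(C)(C)OC(=O)C1CCCC1=O | starting material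
2 | tert-butyl (1S)-2-oxo-1-(prop-2-en-1-yl)cyclopentane-1-carboxylate | CC(C)(C)OC(=O)[C@]1(CC=C)CCCC1=O | intermediate
3 | tert-butyl (1R)-2-oxo-1-(prop-2-en-1-yl)cyclopent-3-ene-1-carboxylate | CC(C)(C)OC(=O)[C@]1(CC=C)CC=CC1=O | intermediate
4 | tert-butyl (1S)-2-oxo-1-(2-oxopropyl)cyclopent-3-ene-1-carboxylate | CC(C)(C)OC(=O)[C@]1(CC(C)=O)CC=CC1=O | intermediate
5 | tert-butyl (1S,5S)-3,7-dioxobicyclo[3.2.1]octane-1-carboxylate | CC(C)(C)OC(=O)[C@@]12C[C@@H](CC(=O)C1)CC2=O | intermediate
6 | (1S,5S)-3,7-dioxobicyclo[3.2.1]octane-1-carboxylic acid | OC(=O)[C@@]12C[C@@H](CC(=O)C1)CC2=O | intermediate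
7 | 5-hydroxy-4-methylfuran-2(5H)-one | CC1=CC(=O)OC1O | starting material
8 | (5R)-4-methyl-5-{[(1R,2S,5R)-5-methyl-2-(propan-2-yl)cyclohexyl]oxy}furan-2(5H)-one | CC1=CC(=O)O[C@H]1O[C@@H]2C[C@H](C)CC[C@H]2C(C)C | intermediate
9 | tert-butyldimethyl(prop-2-yn-1-yloxy)silane | C#CCO[Si](C)(C)C(C)(C)C | starting material
10 | 5-{[tert-butyl(dimethyl)silyl]oxy}pent-3-yn-1-ol | OCCC#CCO[Si](C)(C)C(C)(C)C | intermediate
11 | [(5-bromopent-2-yn-1-yl)oxy](tert-butyl)dimethylsilane | BrCCC#CCO[Si](C)(C)C(C)(C)C | intermediate
12 | Grignard reagent, bromo{5-[(tert-butyldimethylsilyl)oxy]pent-3-yn-1-yl}magnesium | Br[Mg]CCC#CCO[Si](C)(C)C(C)(C)C | intermediate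
13 | trimethylsilyl ketene acetal of the 4,5-trans conjugate adduct (C4 and acetal carbon as in 14) | C[C@@]1(CCC#CCO[Si](C)(C)C(C)(C)C)C=C(O[Si](C)(C)C)O[C@H]1O[C@@H]2C[C@H](C)CC[C@H]2C(C)C | intermediate
14 | (4S,5R)-3-chloro-4-{5-[(tert-butyldimethylsilyl)oxy]pent-3-yn-1-yl}-4-methyl-5-{[(1R,2S,5R)-5-methyl-2-(propan-2-yl)cyclohexyl]oxy}oxolan-2-one (C3 epimers) | C[C@@]1(CCC#CCO[Si](C)(C)C(C)(C)C)C(Cl)C(=O)O[C@H]1O[C@@H]2C[C@H](C)CC[C@H]2C(C)C | intermediate
15 | (4S)-3-chloro-5-hydroxy-4-(5-hydroxypent-3-yn-1-yl)-4-methyloxolan-2-one (lactol, C3 and C5 epimers) | C[C@@]1(CCC#CCO)C(Cl)C(=O)OC1O | intermediate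
16 | (3S)-2-chloro-8-hydroxy-3-(hydroxymethyl)-3-methyloct-6-ynoic acid (C2 epimers) | OC[C@](C)(CCC#CCO)C(Cl)C(=O)O | intermediate
17 | (4S)-3-chloro-4-(5-hydroxypent-3-yn-1-yl)-4-methyloxolan-2-one (C3 epimers) | C[C@@]1(CCC#CCO)C(Cl)C(=O)OC1 | intermediate
18 | (1S,5S)-3,7-dioxobicyclo[3.2.1]octane-1-carbonyl chloride | ClC(=O)[C@@]12C[C@@H](CC(=O)C1)CC2=O | intermediate
19 | 5-[(3S)-4-chloro-3-methyl-5-oxooxolan-3-yl]pent-2-yn-1-yl (1S,5S)-3,7-dioxobicyclo[3.2.1]octane-1-carboxylate | C[C@@]1(CCC#CCOC(=O)[C@@]23C[C@@H](CC(=O)C2)CC3=O)C(Cl)C(=O)OC1 | intermediate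
20 | tricyclic (E)-alkylidene keto lactone (4S,8S,9S,13S): δ-lactone fused at C8–C9 to the 11,15-dioxobicyclo[3.2.1]octane, exocyclic C10=C1 (C2 cis to C9), chain C2–C3 to C4 of the α-chloro γ-lactone | C[C@@]1(CC/C=C2/COC(=O)[C@@]34C[C@@H](CC(=O)[C@@H]23)CC4=O)C(Cl)C(=O)OC1 | intermediate
21 | 11-alcohol of 20 (4S,8S,9S,11R,13S; equatorial OH cis to C10) | C[C@@]1(CC/C=C2/COC(=O)[C@@]34C[C@@H](C[C@@H](O)[C@@H]23)CC4=O)C(Cl)C(=O)OC1 | intermediate
22 | enol δ-lactone (4S,8S,9S,11R,13S): C10=C20 endocyclic, C1 CH2, C5–C10 bond missing | C[C@@]1(CCCC2=COC(=O)[C@@]34C[C@@H](C[C@@H](O)[C@@H]23)CC4=O)C(Cl)C(=O)OC1 | intermediate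
23 | pentacyclic dilactone (4R,5R,8S,9S,10R,11R,13S): 11-hydroxy-15-oxo-6,19:7,20-dilactone, C16 CH2, no C17 | C[C@@]12CCC[C@]3(COC(=O)[C@@]45C[C@@H](C[C@@H](O)[C@H]43)CC5=O)[C@@H]1C(=O)OC2 | intermediate
24 | 16-methylene-15-ketone (4R,5R,8S,9S,10R,11R,13S) | C[C@@]12CCC[C@]3(COC(=O)[C@@]45C[C@@H](C[C@@H](O)[C@H]43)C(=C)C5=O)[C@@H]1C(=O)OC2 | intermediate
25 | 17-(4,4,5,5-tetramethyl-1,3,2-dioxaborolan-2-yl) ketone (4R,5R,8S,9S,10R,11R,13S,16R) | C[C@@]12CCC[C@]3(COC(=O)[C@@]45C[C@@H](C[C@@H](O)[C@H]43)[C@@H](CB6OC(C)(C)C(C)(C)O6)C5=O)[C@@H]1C(=O)OC2 | intermediate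
26 | CNP0555433.1 (4R,5R,8S,9S,10R,11R,13S,16S) | C[C@@]12CCC[C@]3(COC(=O)[C@@]45C[C@@H](C[C@@H](O)[C@H]43)[C@@H](CO)C5=O)[C@@H]1C(=O)OC2 | target

**Step count and risks**

Total step count: 18. Longest linear sequence: 13 steps (steps 1–5 and 11–18).

Steps most likely to fail:

1. Step 15 (key step). Hydrogen transfer from the stannane to the C5 radical, or a 1,5-hydrogen shift from allylic C1, may outrun the cyclisation, and facial selection at C10 may be incomplete. Fallback: setting out from 22, the radical is generated without any hydride donor by copper-mediated atom transfer (Kharasch-type cyclisation; CuCl, tris(2-pyridylmethyl)amine, 1,2-dichloroethane, 80 °C). The cyclised radical is then capped by chlorine to give the spiro-cyclised C20 chloride F1. Its acylal-type C–Cl bond is afterwards reduced with Bu3SnH and 2,2′-azobis(2-methylpropionitrile), which returns to the route at 23.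

2. Step 12. Enamine formation on the hindered C9 side and the need for the disfavoured s-cis ester rotamer may stall the closure, and the amine may draw the β,γ-alkene of the product into conjugation with the C11 ketone, with loss of the C9 centre. Fallback: an amine-free route from 19. Soft enolisation with TBSOTf and Et3N gives the C9=C11 tert-butyldimethylsilyl enol ether F2 (its C11=C12 regioisomer is hydrolysed back to 19 and recycled). Cationic monovalent gold (Ph3PAuNTf2, CH2Cl2/MeOH) then effects the 6-exo-dig carbocyclisation of the enol silane onto the alkyne, returning to the route at 20.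

3. Step 14. The hydrogen shift may stall on the trisubstituted alkene or run toward C9=C10 or C1=C2 instead of C10=C20. Fallback: setting out from 21, the separate metal-hydride isomerisation is dropped and the transposition is merged into the radical step. A thiol co-catalyst (tert-dodecanethiol) in the tin-hydride medium abstracts the oxygen-activated allylic C20–H (polarity-reversal catalysis) and returns hydrogen to C1 of the allyl radical, so the enol lactone forms in the flask and is trapped at once by the C5 radical. This returns to the route at 23 and makes no compound outside the list (F0).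

Further compounds
F1 | step 15 | C20 chloride of 23 (atom-transfer cyclisation product, 4R,5R,8S,9R,10R,11R,13S, C20 epimers) | C[C@@]12CCC[C@]3(C(Cl)OC(=O)[C@@]45C[C@@H](C[C@@H](O)[C@H]43)CC5=O)[C@@H]1C(=O)OC2
F2 | step 12 | C9=C11 tert-butyldimethylsilyl enol ether of 19 | C[C@@]1(CCC#CCOC(=O)[C@@]23C[C@@H](CC(O[Si](C)(C)C(C)(C)C)=C2)CC3=O)C(Cl)C(=O)OC1
F0 | step 14 | none | none
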